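The ring is numbered as in shikimate: C1 carries CO2Me, C2 is the vinylic CH, C3–C5 are the oxygenated carbons and C6 is the CH2. The cyclohexene is cut on both sides of its C1=C2 enoate, so that C2–C3 and C1–C6 come from one Diels–Alder reaction of a 1-silyloxybutadiene (C3–C6) with methyl (E)-3-nitroacrylate (C1–C2). The feature used is the 1,3-relation of the C3 oxygen and the C1 ester, opposite to what acrylate or propiolate gives. A nitro group on C2 overrides the ester and then leaves as nitrous acid to unveil C1=C2. A chiral hydrogen-bond donor sets C3. The C3 hydroxyl then directs a syn C4–C5 epoxide, which the acid opens at C5.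

Key step: step 3

Assumption: (E)-3-methylpent-2-enoic acid and E-rich 1-(trimethylsilyloxy)buta-1,3-diene are catalogue reagents; the Z-diene cannot adopt the s-cis geometry and is a bystander.

Step 1
Reactants: 1 methyl acrylate
Product: 2 methyl 2-iodo-3-nitropropanoate (racemic)
Conditions: N2O4, I2, Et2O, 0 °C → rt
Reagents that add atoms: dinitrogen tetroxide O=[N+]([O-])[N+](=O)[O-]; iodine II
Why: Iodonitration of the acrylate by nitryl iodide formed in the flask, with NO2 adding to the unsubstituted CH2 terminus and iodine capturing the α-ester radical, is the established entry to β-nitroacrylates.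

Step 2
Reactants: 2 methyl 2-iodo-3-nitropropanoate
Product: 3 methyl (E)-3-nitroacrylate
Conditions: NaOAc (anhydrous), Et2O, 0 °C → rt
Reagents that add atoms: none
Why: Acetate-mediated E1cB dehydroiodination (proton α to nitro, iodide from the α-ester carbon) should give the conjugated nitroalkene as the more stable E isomer.

Step 3
Reactants: 3 methyl (E)-3-nitroacrylate; 4 (E)-1-(trimethylsilyloxy)buta-1,3-diene
Product: 7 methyl (3S)-3-hydroxycyclohexa-1,4-diene-1-carboxylate, via nitro cycloadduct 5 (not isolated), via silyl dienyl ether 6 (not isolated)
Conditions: diene in 1.5-fold excess, N,N'-(trans-cyclohexane-1,2-diyl)bis{N'-[3,5-bis(trifluoromethyl)phenyl]thiourea} (10 mol %; the enantiomer that delivers 3S is to be fixed in a first screen), toluene, −78 → −40 °C; then DBU, THF, −40 → 0 °C; then dilute aq. citric acid, THF, 0 °C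
Reagents that add atoms: none
Why: Proposed new method: normal-demand [4+2] cycloaddition in which the diene HOMO (largest coefficient at its CH2 terminus, the future C6) meets the nitroacrylate LUMO (largest coefficient at the carbon β to nitro, the future C1), so that C1–C6 and C2–C3 form together and nitro, not the ester, fixes the 1,3-relation of C3–O and C1–CO2Me. The closest known reaction type is the thermal Diels–Alder reaction of 1-oxygenated dienes with β-nitroacrylates followed by base-induced loss of nitrous acid; what is new is the chiral double hydrogen-bond donor, which should bind the nitro oxygens as such thioureas do in asymmetric nitroalkene additions, lower the LUMO and shield one face of the dienophile. The six-membered carbocycle is closed by a concerted suprafacial cycloaddition of the s-cis diene (endo-nitro transition state, silyloxy and nitro cis in 5). C3 is the only lasting stereocentre and its S configuration is set by the catalyst-controlled face of approach; the centres at C1 and C2 are erased when DBU removes the C1–H α to the ester and nitrite leaves from C2 (E1cB), which can place the new double bond only at C1=C2. Deprotonation at C2 to the nitronate should be faster but reversible and unproductive, because silyloxide on C3 is a poor leaving group. The step needs regiocontrol (nitro outweighs ester, reinforced by catalyst binding at nitro), suppression of the racemic background reaction (low temperature, non-polar solvent) and an intact O–Si bond until nitrite has left (a free β-nitro alcohol would open by retro-Henry reaction and lose C3), after which dilute aqueous acid frees the C3 hydroxyl without dehydrating the skipped dienol.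

Step 4
Reactants: 7 methyl (3S)-3-hydroxycyclohexa-1,4-diene-1-carboxylate
Product: 8 methyl (1S,5R,6R)-5-hydroxy-7-oxabicyclo[4.1.0]hept-3-ene-3-carboxylate (epoxide cis to the hydroxyl)
Conditions: mCPBA, Na2HPO4, CH2Cl2, 0 °C
Reagents that add atoms: 3-chloroperoxybenzoic acid (mCPBA) OOC(=O)c1cccc(Cl)c1
Why: Henbest hydroxyl-directed epoxidation: the allylic C3–OH hydrogen-bonds to the peracid and delivers oxygen to the syn face of the electron-rich C4=C5 bond (the ester-conjugated C1=C2 is inert to peracid), which sets C4 and C5 cis to C3–O.

Step 5
Reactants: 8 methyl (1S,5R,6R)-5-hydroxy-7-oxabicyclo[4.1.0]hept-3-ene-3-carboxylate; 9 (E)-3-methylpent-2-enoic acid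
Product: 10 methyl (1S,5R,6S)-5-{[(2E)-3-methylpent-2-enoyl]oxy}-7-oxabicyclo[4.1.0]hept-3-ene-3-carboxylate
Conditions: N,N'-dicyclohexylcarbodiimide (DCC), 4-(dimethylamino)pyridine (cat.), CH2Cl2, 0 °C → rt
Reagents that add atoms: none
Why: Steglich esterification acylates the C3 oxygen without touching the C3–O bond (retention; the descriptor at the adjacent epoxide carbon changes only because the priorities change) under neutral conditions that spare the epoxide.

Step 6
Reactants: 10 methyl (1S,5R,6S)-5-{[(2E)-3-methylpent-2-enoyl]oxy}-7-oxabicyclo[4.1.0]hept-3-ene-3-carboxylate; 9 (E)-3-methylpent-2-enoic acid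
Product: 11 methyl (3R,4S,5R)-4-hydroxy-3,5-bis{[(2E)-3-methylpent-2-enoyl]oxy}cyclohex-1-ene-1-carboxylate (target)
Conditions: (R,R)-N,N'-bis(3,5-di-tert-butylsalicylidene)-1,2-cyclohexanediaminocobalt (divalent cobalt, C36H52CoN2O2, 5 mol %, oxidised by air to the trivalent cobalt carboxylate), iPr2NEt (1 equiv), t-BuOMe, air, rt
Reagents that add atoms: none
Why: Cobalt-salen-catalysed ring opening of an epoxide by a carboxylic acid is an SN2 addition of one molecule of 9 to 10 with no by-product, in which the ammonium carboxylate formed from 9 and iPr2NEt should attack the cobalt-activated epoxide at C5, the carbon remote from the electron-withdrawing C3 acyloxy group and the one reached by trans-diaxial attack (as in nucleophilic openings of the analogous shikimate-derived 3-alkoxy-4,5-epoxide), so that inversion at C5 gives the 4,5-trans arrangement and leaves the C4 hydroxyl free and cis to the C3 ester.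

Compound list
1 | methyl acrylate | C=CC(=O)OC | starting material
2 | methyl 2-iodo-3-nitropropanoate (racemic) | COC(=O)C(I)C[N+](=O)[O-] | intermediate
3 | methyl (E)-3-nitroacrylate | COC(=O)/C=C/[N+](=O)[O-] | intermediate
4 | (E)-1-(trimethylsilyloxy)buta-1,3-diene | C=C/C=C/O[Si](C)(C)C | starting material
5 | methyl (1S,5S,6R)-6-nitro-5-(trimethylsilyloxy)cyclohex-3-ene-1-carboxylate (nitro cis to silyloxy, ester trans to nitro) | C[Si](C)(C)O[C@@H]1[C@H]([N+](=O)[O-])[C@@H](C(=O)OC)CC=C1 | intermediate
6 | methyl (3S)-3-(trimethylsilyloxy)cyclohexa-1,4-diene-1-carboxylate | C[Si](C)(C)O[C@@H]1C=C(C(=O)OC)CC=C1 | intermediate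
7 | methyl (3S)-3-hydroxycyclohexa-1,4-diene-1-carboxylate | O[C@@H]1C=C(C(=O)OC)CC=C1 | intermediate
8 | methyl (1S,5R,6R)-5-hydroxy-7-oxabicyclo[4.1.0]hept-3-ene-3-carboxylate | O[C@@H]1C=C(C(=O)OC)C[C@@H]2O[C@H]12 | intermediate
9 | (E)-3-methylpent-2-enoic acid | CC/C(C)=C/C(=O)O | starting material
10 | methyl (1S,5R,6S)-5-{[(2E)-3-methylpent-2-enoyl]oxy}-7-oxabicyclo[4.1.0]hept-3-ene-3-carboxylate | CC/C(C)=C/C(=O)O[C@@H]1C=C(C(=O)OC)C[C@@H]2O[C@H]12 | intermediate
11 | methyl (3R,4S,5R)-4-hydroxy-3,5-bis{[(2E)-3-methylpent-2-enoyl]oxy}cyclohex-1-ene-1-carboxylate | CC/C(C)=C/C(=O)O[C@@H]1C=C(C(=O)OC)C[C@@H](OC(=O)/C=C(\C)CC)[C@@H]1O | target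

Total step count: 6. Longest linear sequence: 6 steps (1 → 2 → 3 → 7 → 8 → 10 → 11).

Steps most likely to fail

Step 3 (Proposed new method). Facial discrimination by the hydrogen-bond donor may be too weak, the uncatalysed background cycloaddition may erode the enantiomeric purity, or the partners may drift into a hetero-Diels–Alder or Mukaiyama–Michael pathway. The fallback sets out from 3 and 4 and uses known chemistry: the uncatalysed thermal cycloaddition (toluene, 0 °C → rt), DBU and the same acidic work-up should give, through the racemic cycloadduct F1 and the racemic silyl dienyl ether F2, the racemic dienol F3. Kinetic resolution with Candida antarctica lipase B and vinyl acetate in t-BuOMe should acetylate the R enantiomer to the acetate F4 (Kazlauskas rule, the ester-bearing ring arm as the large group) and leave 7, where the route is rejoined.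

Step 4. The doubly allylic alcohol may lose water to methyl benzoate under the acidic by-product, or syn direction may be weak in the flat dienol.

Step 6. The carboxylate may attack C4 instead of C5, an acyl group may migrate onto the freed C4 hydroxyl, or base may remove the γ-proton at C3 and open the epoxide by elimination. The fallback sets out from 10 and separates oxygen delivery from acylation: acid-catalysed hydrolysis (HClO4 cat., THF–H2O, 0 °C), in which the developing positive charge avoids C4 next to the acyloxy group, should give the 4,5-trans-diol F5. The less hindered C5 hydroxyl is then esterified with 9 (DCC, 4-(dimethylamino)pyridine, −20 °C) to reach 11.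

Further compounds
F1 | step 3 | racemic methyl 6-nitro-5-(trimethylsilyloxy)cyclohex-3-ene-1-carboxylate (relative configuration as in 5) | C[Si](C)(C)OC1C=CCC(C(=O)OC)C1[N+](=O)[O-]
F2 | step 3 | racemic methyl 3-(trimethylsilyloxy)cyclohexa-1,4-diene-1-carboxylate | C[Si](C)(C)OC1C=C(C(=O)OC)CC=C1
F3 | step 3 | racemic methyl 3-hydroxycyclohexa-1,4-diene-1-carboxylate | OC1C=C(C(=O)OC)CC=C1
F4 | step 3 | methyl (3R)-3-acetoxycyclohexa-1,4-diene-1-carboxylate | CC(=O)O[C@H]1C=C(C(=O)OC)CC=C1
F5 | step 6 | methyl (3R,4S,5R)-4,5-dihydroxy-3-{[(2E)-3-methylpent-2-enoyl]oxy}cyclohex-1-ene-1-carboxylate | CC/C(C)=C/C(=O)O[C@@H]1C=C(C(=O)OC)C[C@@H](O)[C@@H]1O
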